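**Retrosynthetic overview**
- The target is epioritin-(4β→6)-epioritin-4α-ol, formally two molecules of teracacidin (epioritin-4α-ol) minus water; the C4–C6 interflavanyl bond is made last by biomimetic self-condensation.
- Teracacidin ⇒ (2S)-flav-3-ene: both carbinol C–O bonds (C3, C4) come from a bromonium-triggered carboxylative cis-dioxygenation on the face syn to the 2-aryl group.
- (2S)-Flav-3-ene ⇒ chalcone-derived allylic alcohol: the key step is an enantioselective O1–C2 bond formation (oxa-6π closure of a vinyl o-quinone methide) that closes the pyran ring and sets C2.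
- Allylic alcohol ⇒ chalcone ⇒ gallacetophenone + 4-(allyloxy)benzaldehyde.
- Ring order: A and B rings are bought; the pyran C ring is closed in step 4; both halves of the dimer are the same monomer, joined in step 7.

Assumption: the sense of induction of the chiral acid in step 4 is not predictable, so the catalyst antipode that gives the (2S)-chromene is chosen after a two-run screen.

**Step 1**
Reactants: 1 2',3',4'-trihydroxyacetophenone (gallacetophenone)
Product: 2 1-[2-hydroxy-3,4-bis(allyloxy)phenyl]ethan-1-one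
Conditions: allyl bromide (2.05 eq), K2CO3 (2.1 eq), acetone, 50 °C
Reagents that add atoms: allyl bromide, C=CCBr
Why: Williamson etherification in which the 2-OH, hydrogen-bonded to the acetyl carbonyl, stays free so that only the 3- and 4-OH are allylated.

**Step 2**
Reactants: 2 1-[2-hydroxy-3,4-bis(allyloxy)phenyl]ethan-1-one; 3 4-(allyloxy)benzaldehyde
Product: 4 (E)-1-[2-hydroxy-3,4-bis(allyloxy)phenyl]-3-[4-(allyloxy)phenyl]prop-2-en-1-one
Conditions: KOH (50% aq.), EtOH, rt
Reagents that add atoms: none
Why: Claisen–Schmidt aldol condensation, whose E1cB dehydration gives only the (E)-chalcone and to which allyl ethers are inert.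

**Step 3**
Reactants: 4 (E)-1-[2-hydroxy-3,4-bis(allyloxy)phenyl]-3-[4-(allyloxy)phenyl]prop-2-en-1-one
Product: 5 rac-(E)-1-[2-hydroxy-3,4-bis(allyloxy)phenyl]-3-[4-(allyloxy)phenyl]prop-2-en-1-ol
Conditions: NaBH4, CeCl3·7H2O, MeOH/THF, −20 °C; pH 7 buffer work-up, no silica, used crude at once
Reagents that add atoms: none
Why: Luche 1,2-reduction of the enone; the carbinol centre is racemic and is erased in step 4, and the neutral work-up prevents premature (racemic) ring closure.

**Step 4**
Reactants: 5 rac-(E)-1-[2-hydroxy-3,4-bis(allyloxy)phenyl]-3-[4-(allyloxy)phenyl]prop-2-en-1-ol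
Product: 7 (2S)-7,8-bis(allyloxy)-2-[4-(allyloxy)phenyl]-2H-chromene, via vinyl o-quinone methide 6 (not isolated)
Conditions: confined chiral BINOL-derived imidodiphosphoric acid (5 mol %), 5 Å MS, toluene (0.02 M), −40 °C, dark
Reagents that add atoms: none
Why: Proposed new method: a catalytic enantioselective dehydrative oxa-6π ring closure in which the chiral acid dehydrates the o-hydroxybenzylic allylic alcohol to the vinyl o-quinone methide 6, holds it by a hydrogen bond (ion pair in the limit) to its carbonyl oxygen inside the confined pocket and so selects one helical s-cis conformer for the disrotatory closure that forms the O1–C2 bond and sets C2 (S), the only reagent-controlled stereocentre of the route; the closest known reaction types are chiral phosphoric acid-catalysed additions to o-quinone methides made in situ from o-hydroxybenzyl alcohols, chiral Brønsted acid contact-ion-pair allylic etherification to 2,2-disubstituted 2H-chromenes and Pd-catalysed asymmetric 6-endo allylic etherification.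

**Step 5**
Reactants: 7 (2S)-7,8-bis(allyloxy)-2-[4-(allyloxy)phenyl]-2H-chromene
Product: 9 7,8-bis(allyloxy)-2-[4-(allyloxy)phenyl]chromane-3,4-diyl carbonate (all-cis cyclic carbonate; CIP 2R,3S,4R), via trans-bromohydrin 8 (not isolated)
Conditions: NBS (1.05 eq), MeCN/H2O 9:1, −10 °C, dark; then DBU (2.5 eq), CO2 (5 bar), 25 °C; recrystallise to raise ee
Reagents that add atoms: water, O; carbon dioxide, O=C=O
Why: Bromohydrin formation followed by carboxylative cyclisation of the halohydrin to a cyclic carbonate: Br+ adds anti to the C2 aryl group, water opens at benzylic C4 trans to bromine, and the carboxylated C4 alkoxide displaces the C3 bromide with inversion, so both oxygens end up cis to each other and to the 2-aryl group (3α,4α), which osmylation (anti to the aryl group) cannot deliver.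

**Step 6**
Reactants: 9 7,8-bis(allyloxy)-2-[4-(allyloxy)phenyl]chromane-3,4-diyl carbonate
Product: 11 teracacidin (2R,3R,4R)-2-(4-hydroxyphenyl)chromane-3,4,7,8-tetrol, via tri-O-allyl diol 10 (not isolated)
Conditions: K2CO3 (0.2 eq), MeOH, 0 °C; then Pd(PPh3)4 (5 mol %), morpholine (10 eq), THF/MeOH, rt, Ar; AcOH quench, Sephadex LH-20
Reagents that add atoms: none
Why: Base-catalysed transesterification frees the cis-diol and Pd(0)-catalysed Tsuji–Trost deallylation (allyl transfer to morpholine) frees the three phenols, leaving the labile benzylic 4-OH and all stereocentres untouched, which hydrogenolysis or acid would not.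

**Step 7**
Reactants: 11 teracacidin (two molecules)
Product: 13 epioritin-(4β→6)-epioritin-4α-ol (the target), via quinone methide 12 (not isolated)
Conditions: AgBF4 (1.5 eq), THF (0.2 M), 0 °C, Ar, dark, stopped at about 40% conversion; aq. NaHCO3; Sephadex LH-20 then RP-HPLC; 11 recovered
Reagents that add atoms: none
Why: Biomimetic Friedel–Crafts-type flavan-4-yl coupling (self-condensation of a flavan-3,4-diol) in which Lewis acid-assisted loss of the 4-OH gives the C4 cation/quinone methide 12, attacked on the β-face, anti to the axial 3-OH, by C6 of a second molecule of 11 (ortho to 7-OH, para to the ring oxygen, less hindered than C5), which sets the upper C4 (S, 3,4-trans) while the 4α-OH of the nucleophilic unit is kept.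

**Compound list**
1 | 2',3',4'-trihydroxyacetophenone (gallacetophenone) | CC(=O)c1ccc(O)c(O)c1O | starting material
2 | 1-[2-hydroxy-3,4-bis(allyloxy)phenyl]ethan-1-one | CC(=O)c1ccc(OCC=C)c(OCC=C)c1O | intermediate
3 | 4-(allyloxy)benzaldehyde | O=Cc1ccc(OCC=C)cc1 | starting material
4 | (E)-1-[2-hydroxy-3,4-bis(allyloxy)phenyl]-3-[4-(allyloxy)phenyl]prop-2-en-1-one | O=C(/C=C/c1ccc(OCC=C)cc1)c1ccc(OCC=C)c(OCC=C)c1O | intermediate
5 | rac-(E)-1-[2-hydroxy-3,4-bis(allyloxy)phenyl]-3-[4-(allyloxy)phenyl]prop-2-en-1-ol | OC(/C=C/c1ccc(OCC=C)cc1)c1ccc(OCC=C)c(OCC=C)c1O | intermediate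
6 | (6Z)-2,3-bis(allyloxy)-6-[(2E)-3-[4-(allyloxy)phenyl]prop-2-en-1-ylidene]cyclohexa-2,4-dien-1-one (vinyl o-quinone methide) | C=CCOc1ccc(/C=C/C=C2\C(=O)C(OCC=C)=C(OCC=C)C=C2)cc1 | intermediate (not isolated)
7 | (2S)-7,8-bis(allyloxy)-2-[4-(allyloxy)phenyl]-2H-chromene | C=CCOc1ccc2c(c1OCC=C)O[C@H](c1ccc(OCC=C)cc1)C=C2 | intermediate
8 | (2R,3S,4R)-7,8-bis(allyloxy)-2-[4-(allyloxy)phenyl]-3-bromochroman-4-ol (2,3-trans-3,4-trans bromohydrin) | C=CCOc1ccc2c(c1OCC=C)O[C@H](c1ccc(OCC=C)cc1)[C@@H](Br)[C@@H]2O | intermediate (not isolated)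
9 | (2R,3S,4R)-7,8-bis(allyloxy)-2-[4-(allyloxy)phenyl]chromane-3,4-diyl carbonate (cis-fused cyclic carbonate, both oxygens cis to the 2-aryl group) | C=CCOc1ccc2c(c1OCC=C)O[C@H](c1ccc(OCC=C)cc1)[C@@H]1OC(=O)O[C@H]21 | intermediate
10 | (2R,3R,4R)-7,8-bis(allyloxy)-2-[4-(allyloxy)phenyl]chromane-3,4-diol | C=CCOc1ccc2c(c1OCC=C)O[C@H](c1ccc(OCC=C)cc1)[C@H](O)[C@@H]2O | intermediate (not isolated)
11 | teracacidin (epioritin-4α-ol), (2R,3R,4R)-2-(4-hydroxyphenyl)chromane-3,4,7,8-tetrol | Oc1ccc2c(c1O)O[C@H](c1ccc(O)cc1)[C@H](O)[C@@H]2O | intermediate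
12 | (2R,3R)-3,8-dihydroxy-2-(4-hydroxyphenyl)-2,3-dihydro-7H-chromen-7-one (A-ring quinone methide of 11, conjugate base of its C4 cation) | O=C1C(O)=C2O[C@H](c3ccc(O)cc3)[C@H](O)C=C2C=C1 | intermediate (not isolated)
13 | epioritin-(4β→6)-epioritin-4α-ol, (2R,3R,4R)-6-[(2R,3R,4S)-3,7,8-trihydroxy-2-(4-hydroxyphenyl)chroman-4-yl]-2-(4-hydroxyphenyl)chromane-3,4,7,8-tetrol | Oc1ccc([C@H]2Oc3c(ccc(O)c3O)[C@H](c3cc4c(c(O)c3O)O[C@H](c3ccc(O)cc3)[C@H](O)[C@@H]4O)[C@H]2O)cc1 | target

**Totals**
Total step count: 7. Longest linear sequence: 7 steps (1 → 13; compound 3 is bought).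

**Steps most likely to fail**

Step 4 (the proposed new reaction). Risks are a racemic background closure of free 6, light- or acid-induced ring opening of 7 (racemisation) and acid-triggered oligomerisation of the electron-rich chromene. The fallback uses known chemistry, sets out from chalcone 4 and returns at 7. Chalcone 4 is cyclised with NaOAc in refluxing EtOH to racemic 7,8-bis(allyloxy)-2-[4-(allyloxy)phenyl]chroman-4-one F1. A Noyori-type asymmetric transfer hydrogenation run as a kinetic resolution (RuCl(p-cymene)(TsDPEN), HCO2H/Et3N, stopped near 50% conversion) reduces the (2S)-enantiomer to (2S,4S)-7,8-bis(allyloxy)-2-[4-(allyloxy)phenyl]chroman-4-ol F2, which is separated from unreacted (2R)-flavanone. Dehydration of F2 with Burgess reagent (THF, 50 °C) gives 7.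

Step 5. Risks are bromination of the electron-rich rings or allyl groups, hydrolysis of a transient 3,4-epoxide by the water present, and incomplete carbonate closure. The fallback sets out from 7 and returns at 11; it fixes the C4 configuration by anchimeric equilibration instead of carbonate closure. Bromohydrin 8 is made as before but isolated and closed with K2CO3 in dry acetone to (2R,3R,4R)-7,8-bis(allyloxy)-2-[4-(allyloxy)phenyl]-3,4-epoxychromane F3 (epoxide syn to the aryl group). Opening and acetylation with Ac2O/AcOH/NaOAc gives (2R,3S,4S)-7,8-bis(allyloxy)-2-[4-(allyloxy)phenyl]chromane-3,4-diyl diacetate F4 (3,4-trans; any 4-epimer converges). TsOH (cat.) in wet AcOH ionises C4 with participation of the 3-acetate (cis-fused acetoxonium ion, opened by water at the acyl carbon) to give (2R,3R,4R)-7,8-bis(allyloxy)-2-[4-(allyloxy)phenyl]-4-hydroxychroman-3-yl acetate F5. The conditions of step 6 (K2CO3/MeOH, then Pd(PPh3)4/morpholine) convert F5 into 11.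

Step 7. Risks are ether-linked (C4–O) dimers, the (4β→5) regioisomer, trimers, and C4 epimerisation of the lower unit; the isolated yield will be modest even with recovery of 11. The fallback sets out from 11 and returns at 13; it separates the electrophile and nucleophile roles. Part of 11 is thiolysed (phenylmethanethiol, cat. AcOH, EtOH, 40 °C) to (2R,3S,4S)-4-(benzylsulfanyl)-2-(4-hydroxyphenyl)chromane-3,7,8-triol F6 (4β-benzylsulfanyl-epioritin). F6 is then activated thiophilically with AgBF4 in THF at 0 °C in the presence of 4 equivalents of 11. Only F6 ionises, the excess nucleophile suppresses oligomers, and β-attack by C6 of 11 gives 13 directly, with no deprotection.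

**Further compounds**
F1 | step 4 | rac-7,8-bis(allyloxy)-2-[4-(allyloxy)phenyl]chroman-4-one | C=CCOc1ccc2c(c1OCC=C)OC(c1ccc(OCC=C)cc1)CC2=O
F2 | step 4 | (2S,4S)-7,8-bis(allyloxy)-2-[4-(allyloxy)phenyl]chroman-4-ol | C=CCOc1ccc2c(c1OCC=C)O[C@H](c1ccc(OCC=C)cc1)C[C@@H]2O
F3 | step 5 | (2R,3R,4R)-7,8-bis(allyloxy)-2-[4-(allyloxy)phenyl]-3,4-epoxychromane | C=CCOc1ccc2c(c1OCC=C)O[C@H](c1ccc(OCC=C)cc1)[C@@H]1O[C@H]21
F4 | step 5 | (2R,3S,4S)-7,8-bis(allyloxy)-2-[4-(allyloxy)phenyl]chromane-3,4-diyl diacetate | C=CCOc1ccc2c(c1OCC=C)O[C@H](c1ccc(OCC=C)cc1)[C@H](OC(C)=O)[C@H]2OC(C)=O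
F5 | step 5 | (2R,3R,4R)-7,8-bis(allyloxy)-2-[4-(allyloxy)phenyl]-4-hydroxychroman-3-yl acetate | C=CCOc1ccc2c(c1OCC=C)O[C@H](c1ccc(OCC=C)cc1)[C@H](OC(C)=O)[C@@H]2O
F6 | step 7 | (2R,3S,4S)-4-(benzylsulfanyl)-2-(4-hydroxyphenyl)chromane-3,7,8-triol | Oc1ccc2c(c1O)O[C@H](c1ccc(O)cc1)[C@H](O)[C@H]2SCc1ccccc1
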